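The cyclohexane ring is cut at C-3a–C-7a and C-6–C-7 (1-benzofuranone numbering). The vicinal pair C-7a (lactone oxygen) and C-7 (hydroxyl) is glyoxal. Both flanks are carbonyl-allylation retrons: C-3a carries the exo-methylene carbon C-3, and the quaternary C-6 carries the vinyl group. The key step is a double allylboration annulation of glyoxal with an open-chain bis(allylboronate), which has a 2-(borylmethyl)enoate at one end, a (Z)-γ,γ-disubstituted allylboronate at the other, and already holds C-4 (angelate) and C-5 (isopropenyl). It should close the carbocycle and, by lactonisation, the α-methylene-γ-lactone, setting four stereocentres at once. The aldehyde is made last from the isopropenyl group.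

Key step: step 8

Remark: locants follow the 1-benzofuran-2-one numbering of 20–22 (O-1, C-2, C-3, C-3a, C-4 to C-7, C-7a), also for the atoms of open-chain precursors that end up there; glyoxal is assumed to be used as the anhydrous monomer, freshly generated from its commercial trimer dihydrate over P2O5.

Step 1
Reactants: 1 2,4-dimethylpenta-1,3-diene; 2 2,2-dimethoxyacetaldehyde
Product: 5 (2S)-1,1-dimethoxy-4-methyl-3-(prop-1-en-2-yl)pent-4-en-2-ol, via potassium 2,4-dimethylpentadienide 3 (not isolated), via pentadienyl-diisopinocampheylborane 4 (not isolated)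
Conditions: 1, n-BuLi, KOt-Bu, THF, −78 to 0 °C; (−)-Ipc2BCl, Et2O, −78 to 0 °C; anhydrous 2, −78 °C; NaOH, H2O2, 0 °C
Reagents that add atoms: none
Why: Brown-type allylboration: the terminally bound pentadienylborane should react through a closed six-membered transition state at its central (γ) carbon, giving the bis(isopropenyl)methyl group, and the isopinocampheyl groups derived from (+)-α-pinene are expected, by analogy with allylations by this reagent class, to select the aldehyde face that leads to the (S)-carbinol.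

Step 2
Reactants: 5; 6 dibutyl ethenylboronate
Product: 9 (2S,3S,4Z)-5-iodo-1,1-dimethoxy-4-methyl-3-(prop-1-en-2-yl)pent-4-en-2-ol, via mixed butyl ethenylboronate ester 7 (not isolated), via cyclic 1,2-oxaborinine 8 (not isolated)
Conditions: toluene, 50 °C, reduced pressure; second-generation Grubbs catalyst RuCl2(=CHPh)(PCy3)(H2IMes) (10 mol %), CH2Cl2, 40 °C; NaOH (aq), I2, THF, 0 °C
Reagents that add atoms: iodine, [I][I]
Why: Boron-tethered ring-closing metathesis then iododeboronation: the temporary B–O tether closes a six-membered ring onto one of the two diastereotopic isopropenyl groups, which fixes the ring-cis (later Z) alkene and should set the new stereocentre trans to the dimethoxymethyl-bearing carbon (both substituents pseudo-equatorial), and base-mediated iodinolysis of alkenylboronates proceeds with retention.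

Step 3
Reactants: 9; 10 angelic acid [(2Z)-2-methylbut-2-enoic acid]
Product: 11 (2S,3S,4Z)-5-iodo-1,1-dimethoxy-4-methyl-3-(prop-1-en-2-yl)pent-4-en-2-yl (2Z)-2-methylbut-2-enoate
Conditions: 10, 2,4,6-trichlorobenzoyl chloride, Et3N, toluene, 23 °C; then 9, toluene, 75 °C (no DMAP)
Reagents that add atoms: none
Why: Yamaguchi esterification through the mixed 2,4,6-trichlorobenzoic anhydride, run without nucleophilic catalyst to limit Z-to-E isomerisation of the angelate; no stereocentre is touched.

Step 4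
Reactants: 11
Product: 12 (2S,3S,4Z)-5-iodo-4-methyl-1-oxo-3-(prop-1-en-2-yl)pent-4-en-2-yl (2Z)-2-methylbut-2-enoate
Conditions: Et3SiOTf, 2,4,6-collidine, CH2Cl2, 0 °C; then H2O
Reagents that add atoms: water, O
Why: Silyl triflate/collidine acetal cleavage through a collidinium N,O-acetal that water hydrolyses under near-neutral conditions, so that the α-acyloxy stereocentre, the isopropenyl group, the vinyl iodide and the angelate should survive.

Step 5
Reactants: 13 methyl 2-[bis(2,2,2-trifluoroethoxy)phosphoryl]acetate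
Product: 14 methyl 2-[bis(2,2,2-trifluoroethoxy)phosphoryl]-2-bromoacetate (racemic)
Conditions: NaH, THF, 0 °C; Br2, −78 to 0 °C
Reagents that add atoms: bromine, BrBr
Why: Electrophilic α-bromination of the phosphonate-stabilised sodium enolate.

Step 6
Reactants: 12; 14
Product: 15 methyl (2E,4S,5S,6Z)-2-bromo-7-iodo-6-methyl-4-{[(2Z)-2-methylbut-2-enoyl]oxy}-5-(prop-1-en-2-yl)hepta-2,6-dienoate
Conditions: 14, KOt-Bu, 18-crown-6, THF, −78 °C; then 12, −78 °C
Reagents that add atoms: none
Why: Still–Gennari-type Horner–Wadsworth–Emmons olefination: the electron-poor bis(trifluoroethyl) phosphonate should eliminate from the kinetic adduct and place the aldehyde residue cis to the ester, i.e. give the (E)-α-bromoacrylate, while the low temperature protects the α-acyloxy stereocentre.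

Step 7
Reactants: 15
Product: 16 methyl (2Z,4R,5S,6Z)-6-methyl-4-{[(2Z)-2-methylbut-2-enoyl]oxy}-5-(prop-1-en-2-yl)-8-(4,4,5,5-tetramethyl-1,3,2-dioxaborolan-2-yl)-2-[(4,4,5,5-tetramethyl-1,3,2-dioxaborolan-2-yl)methyl]octa-2,6-dienoate
Conditions: ICH2Bpin, Zn dust, THF, 23 °C; then 15, Pd2(dba)3 (2.5 mol %), P(2-furyl)3 (10 mol %), THF, 23 to 40 °C
Reagents that add atoms: 2-(iodomethyl)-4,4,5,5-tetramethyl-1,3,2-dioxaborolane, ICB1OC(C)(C)C(C)(C)O1
Why: Double Negishi coupling: oxidative addition of zerovalent palladium into the C–I and C–Br bonds and transmetalation with the (borylmethyl)zinc reagent go with retention of both alkene geometries, so both allylboronate termini are installed at once and 16 is used without delay.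

Step 8
Reactants: 16; 17 glyoxal (ethanedial)
Product: 20 (3aS,4S,5S,6S,7S,7aR)-6-ethenyl-7-hydroxy-6-methyl-3-methylidene-2-oxo-5-(prop-1-en-2-yl)octahydro-1-benzofuran-4-yl (2Z)-2-methylbut-2-enoate, via open-chain boryloxy aldehyde 18 (not isolated), via cyclohexane bis(boryloxy) ester 19 (not isolated)
Conditions: 16 (0.01 M), Sc(OTf)3 (10 mol %), CH2Cl2, −78 °C; 17 (1.05 equiv, monomer in CH2Cl2) added slowly; −78 to 23 °C; p-TsOH·H2O (10 mol %), 23 °C; aq. NaHCO3
Reagents that add atoms: none
Why: Proposed new method: the Sc(OTf)3-activated 2-(borylmethyl)enoate end of 16 should add first to one carbonyl of glyoxal through a six-membered Zimmerman–Traxler chair, the α-boryloxy aldehyde 18 is then attacked intramolecularly by the (Z)-γ,γ-disubstituted allylboronate through a second chair fused to the forming carbocycle, and the C-7a borate oxygen finally closes the lactone on the methyl ester; the closest known reaction types are the Lewis-acid-catalysed allylboration–lactonisation of 2-alkoxycarbonyl allylboronates, intramolecular allylboration to 2-vinylcycloalkanols and tandem double allylations of dialdehydes with bis-boron reagents, which have not been merged into a bis(allylboronate)–glyoxal annulation. The cyclohexane closes by 6-exo-trig attack of C-6 on the aldehyde carbon C-7, and the γ-lactone by 5-exo-trig acyl substitution at C-2. C-3a and C-7a are set relative to each other by the enoate geometry (the C-4 residue is trans to CH2B, hence equatorial, giving the anti adduct and the trans ring fusion) and relative to C-4 by A(1,3) strain against the cis ester, which holds the C-4 hydrogen in the alkene plane so that glyoxal should approach anti to the bulky C-5 branch. C-6 and C-7 are set by the Z geometry of the second allylboronate (C-5 bond axial in the boron chair, so the hydroxyl becomes axial and trans-diaxial to the methyl group and the vinyl group equatorial) and by the chair of the forming ring, in which the C-3a, C-7a and C-5 substituents are equatorial and only the angelate is axial. The step needs the ester-bearing boronate to win the bimolecular event and one glyoxal per molecule of 16: the first is sought through the neopentyl-like hindrance of the other γ-carbon at −78 °C under Sc(OTf)3 catalysis, the second through slow addition of glyoxal at high dilution.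

Step 9
Reactants: 20
Product: 21 (3aS,4S,5S,6S,7S,7aR)-6-ethenyl-7-hydroxy-5-(3-hydroxyprop-1-en-2-yl)-6-methyl-3-methylidene-2-oxooctahydro-1-benzofuran-4-yl (2Z)-2-methylbut-2-enoate
Conditions: SeO2 (0.5 equiv), t-BuOOH (3 equiv), CH2Cl2, 23 °C
Reagents that add atoms: selenium dioxide, O=[Se]=O; tert-butyl hydroperoxide, CC(C)(C)OO
Why: Selenium dioxide allylic oxidation (ene reaction then 2,3-sigmatropic shift): the isopropenyl group is the only electron-rich alkene with allylic hydrogen, and its methyl group should react in preference to the hindered ring methine, so no stereocentre is affected.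

Step 10
Reactants: 21
Product: 22 (3aS,4S,5R,6S,7S,7aR)-6-ethenyl-7-hydroxy-6-methyl-3-methylidene-2-oxo-5-(3-oxoprop-1-en-2-yl)octahydro-1-benzofuran-4-yl (2Z)-2-methylbut-2-enoate
Conditions: MnO2 (activated, excess), CH2Cl2, 23 °C
Reagents that add atoms: none
Why: MnO2 oxidation, selective for the primary allylic alcohol over the secondary, non-allylic C-7 hydroxyl.

Compound list
1 | 2,4-dimethylpenta-1,3-diene | CC(C)=CC(C)=C | starting material
2 | 2,2-dimethoxyacetaldehyde | COC(OC)C=O | starting material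
3 | potassium 2,4-dimethylpentadienide | [K+].[CH2-]C(C)=CC(C)=C | intermediate
4 | (2,4-dimethylpenta-2,4-dien-1-yl)bis[(1R,2S,3R,5R)-2,6,6-trimethylbicyclo[3.1.1]hept-3-yl]borane | C=C(C)C=C(C)CB([C@@H]1C[C@@H]2C[C@H]([C@H]1C)C2(C)C)[C@@H]1C[C@@H]2C[C@H]([C@H]1C)C2(C)C | intermediate
5 | (2S)-1,1-dimethoxy-4-methyl-3-(prop-1-en-2-yl)pent-4-en-2-ol | C=C(C)C(C(C)=C)[C@H](O)C(OC)OC | intermediate
6 | dibutyl ethenylboronate | C=CB(OCCCC)OCCCC | starting material
7 | butyl (2S)-1,1-dimethoxy-4-methyl-3-(prop-1-en-2-yl)pent-4-en-2-yl ethenylboronate | C=CB(OCCCC)O[C@H](C(OC)OC)C(C(C)=C)C(C)=C | intermediate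
8 | (5S,6S)-2-butoxy-6-(dimethoxymethyl)-4-methyl-5-(prop-1-en-2-yl)-5,6-dihydro-2H-1,2-oxaborinine | CCCCOB1O[C@H](C(OC)OC)[C@@H](C(C)=C)C(C)=C1 | intermediate
9 | (2S,3S,4Z)-5-iodo-1,1-dimethoxy-4-methyl-3-(prop-1-en-2-yl)pent-4-en-2-ol | I/C=C(C)\[C@H](C(C)=C)[C@H](O)C(OC)OC | intermediate
10 | angelic acid, (2Z)-2-methylbut-2-enoic acid | C/C=C(/C)C(=O)O | starting material
11 | (2S,3S,4Z)-5-iodo-1,1-dimethoxy-4-methyl-3-(prop-1-en-2-yl)pent-4-en-2-yl (2Z)-2-methylbut-2-enoate | I/C=C(C)\[C@H](C(C)=C)[C@H](OC(=O)/C(C)=C\C)C(OC)OC | intermediate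
12 | (2S,3S,4Z)-5-iodo-4-methyl-1-oxo-3-(prop-1-en-2-yl)pent-4-en-2-yl (2Z)-2-methylbut-2-enoate | I/C=C(C)\[C@H](C(C)=C)[C@H](OC(=O)/C(C)=C\C)C=O | intermediate
13 | methyl 2-[bis(2,2,2-trifluoroethoxy)phosphoryl]acetate | COC(=O)CP(=O)(OCC(F)(F)F)OCC(F)(F)F | starting material
14 | methyl 2-[bis(2,2,2-trifluoroethoxy)phosphoryl]-2-bromoacetate (racemic) | COC(=O)C(Br)P(=O)(OCC(F)(F)F)OCC(F)(F)F | intermediate
15 | methyl (2E,4S,5S,6Z)-2-bromo-7-iodo-6-methyl-4-{[(2Z)-2-methylbut-2-enoyl]oxy}-5-(prop-1-en-2-yl)hepta-2,6-dienoate | I/C=C(C)\[C@H](C(C)=C)[C@H](OC(=O)/C(C)=C\C)/C=C(\C(=O)OC)Br | intermediate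
16 | methyl (2Z,4R,5S,6Z)-6-methyl-4-{[(2Z)-2-methylbut-2-enoyl]oxy}-5-(prop-1-en-2-yl)-8-(4,4,5,5-tetramethyl-1,3,2-dioxaborolan-2-yl)-2-[(4,4,5,5-tetramethyl-1,3,2-dioxaborolan-2-yl)methyl]octa-2,6-dienoate | CC1(C)OB(C/C=C(C)\[C@H](C(C)=C)[C@H](OC(=O)/C(C)=C\C)/C=C(\C(=O)OC)CB2OC(C)(C)C(C)(C)O2)OC1(C)C | intermediate
17 | glyoxal (ethanedial) | O=CC=O | starting material
18 | open-chain mono-adduct: methyl 2-methylidene-3-[2-oxo-1-(pinacolboryloxy)ethyl]-4-(angeloyloxy)-6-methyl-5-(prop-1-en-2-yl)-8-(pinacolboryl)oct-6-enoate, 6Z, configured as in 20 at the carbons that become C-3a, C-4, C-5 and C-7a | O=C[C@H](OB1OC(C)(C)C(C)(C)O1)[C@@H](C(=C)C(=O)OC)[C@@H](OC(=O)/C(C)=C\C)[C@@H](C(C)=C)/C(C)=C\CB1OC(C)(C)C(C)(C)O1 | intermediate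
19 | methyl 2-[2-(angeloyloxy)-4-ethenyl-4-methyl-5,6-bis(pinacolboryloxy)-3-(prop-1-en-2-yl)cyclohexyl]prop-2-enoate, ring stereocentres as in 20 | C=C[C@]1(C)[C@H](OB2OC(C)(C)C(C)(C)O2)[C@H](OB2OC(C)(C)C(C)(C)O2)[C@@H](C(=C)C(=O)OC)[C@@H](OC(=O)/C(C)=C\C)[C@H]1C(C)=C | intermediate
20 | (3aS,4S,5S,6S,7S,7aR)-6-ethenyl-7-hydroxy-6-methyl-3-methylidene-2-oxo-5-(prop-1-en-2-yl)octahydro-1-benzofuran-4-yl (2Z)-2-methylbut-2-enoate | C=C[C@]1(C)[C@H](O)[C@@H]2OC(=O)C(=C)[C@H]2[C@@H](OC(=O)/C(C)=C\C)[C@H]1C(C)=C | intermediate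
21 | (3aS,4S,5S,6S,7S,7aR)-6-ethenyl-7-hydroxy-5-(3-hydroxyprop-1-en-2-yl)-6-methyl-3-methylidene-2-oxooctahydro-1-benzofuran-4-yl (2Z)-2-methylbut-2-enoate | C=C[C@]1(C)[C@H](O)[C@@H]2OC(=O)C(=C)[C@H]2[C@@H](OC(=O)/C(C)=C\C)[C@H]1C(=C)CO | intermediate
22 | (3aS,4S,5R,6S,7S,7aR)-6-ethenyl-7-hydroxy-6-methyl-3-methylidene-2-oxo-5-(3-oxoprop-1-en-2-yl)octahydro-1-benzofuran-4-yl (2Z)-2-methylbut-2-enoate | C=C[C@]1(C)[C@H](O)[C@@H]2OC(=O)C(=C)[C@H]2[C@@H](OC(=O)/C(C)=C\C)[C@H]1C(=C)C=O | target

Total step count: 10. Longest linear sequence: 9 steps (steps 1–4 and 6–10; step 5 makes the phosphonate 14).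

Steps most likely to fail

Step 8 (Proposed new method). The bimolecular allylation may begin at the more nucleophilic γ,γ-disubstituted boronate instead of the ester-bearing one. The face of the future C-6 would then be chosen without control, giving C-6/C-7 diastereomers. Intermolecular 2:1 coupling or polymerisation of glyoxal may also outrun ring closure. The fallback makes the two bonds in separate, known steps. It sets out from 12. Alkylation of 13 (NaH, ICH2Bpin, THF) would give the borylmethyl phosphonate F1, and Still–Gennari olefination of 12 with F1 (KN(SiMe3)2, 18-crown-6, THF, −78 °C) the iodo-diene mono-boronate F2, in which only one allylboronate is present. Sc(OTf)3-catalysed allylboration of 2 with F2 and acid-induced lactonisation should give the trans-4,5-disubstituted 3-methylidene-oxolan-2-one F3, which carries the dimethoxymethyl group at C-5 and the iodo-diene chain at C-4. Negishi coupling with the (borylmethyl)zinc reagent as in step 7 would give the allylboronate F4, and acetal cleavage as in step 4 the aldehyde F5. F5 should cyclise by intramolecular allylboration to the C-7 borate F6, whose hydrolysis on work-up comes back to the route at 20.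

Step 2. Ring closure onto the 1,1-disubstituted alkene may be sluggish, the mixed boronate tether may be lost by hydrolysis, and the two diastereotopic isopropenyl groups may be poorly discriminated. The fallback replaces the boron tether by a robust silicon tether and sets out from 5. Silylation (chloro(ethenyl)dimethylsilane, imidazole, CH2Cl2) would give the ethenyl(dimethyl)silyl ether F7. Ring-closing metathesis with the molybdenum alkylidene Mo(=CHCMe2Ph)(=N-2,6-i-Pr2C6H3)[OCMe(CF3)2]2 (benzene, 23 to 60 °C) would give the cyclic alkenylsiloxane F8. Iododesilylation with retention (N-iodosuccinimide, (CF3)2CHOH, 0 °C; then KF, MeOH) comes back to the route at 9.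

Step 9. Over-oxidation, competing attack at the ring methine next to the isopropenyl group (loss of the C-5 stereocentre) and selenium-mediated degradation of the α-methylene lactone may occur. The fallback sets out from 20 and uses a Schenck ene reaction with singlet oxygen (O2, tetraphenylporphyrin, visible light, CH2Cl2, 0 °C), which should give the allylic hydroperoxide F9. Reduction with PPh3 comes back to the route at 21.

Further compounds
F1 | step 8 | methyl 2-[bis(2,2,2-trifluoroethoxy)phosphoryl]-3-(4,4,5,5-tetramethyl-1,3,2-dioxaborolan-2-yl)propanoate | COC(=O)C(CB1OC(C)(C)C(C)(C)O1)P(=O)(OCC(F)(F)F)OCC(F)(F)F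
F2 | step 8 | methyl (2Z,4R,5S,6Z)-7-iodo-6-methyl-4-{[(2Z)-2-methylbut-2-enoyl]oxy}-5-(prop-1-en-2-yl)-2-[(4,4,5,5-tetramethyl-1,3,2-dioxaborolan-2-yl)methyl]hepta-2,6-dienoate | I/C=C(C)\[C@H](C(C)=C)[C@H](OC(=O)/C(C)=C\C)/C=C(\C(=O)OC)CB1OC(C)(C)C(C)(C)O1
F3 | step 8 | trans-5-(dimethoxymethyl)-3-methylidene-oxolan-2-one bearing at C-4 the (3Z)-1-(angeloyloxy)-4-iodo-3-methyl-2-(prop-1-en-2-yl)but-3-en-1-yl chain, stereocentres as in 20 | COC(OC)[C@@H]1OC(=O)C(=C)[C@H]1[C@@H](OC(=O)/C(C)=C\C)[C@@H](C(C)=C)/C(C)=C\I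
F4 | step 8 | the analogue of F3 with CH2Bpin in place of iodine | COC(OC)[C@@H]1OC(=O)C(=C)[C@H]1[C@@H](OC(=O)/C(C)=C\C)[C@@H](C(C)=C)/C(C)=C\CB2OC(C)(C)C(C)(C)O2
F5 | step 8 | the aldehyde from F4 (formyl group at C-5 of the oxolanone) | O=C[C@@H]1OC(=O)C(=C)[C@H]1[C@@H](OC(=O)/C(C)=C\C)[C@@H](C(C)=C)/C(C)=C\CB2OC(C)(C)C(C)(C)O2
F6 | step 8 | C-7 O-pinacolborate of 20 | C=C[C@]1(C)[C@H](OB3OC(C)(C)C(C)(C)O3)[C@@H]2OC(=O)C(=C)[C@H]2[C@@H](OC(=O)/C(C)=C\C)[C@H]1C(C)=C
F7 | step 2 | {[(2S)-1,1-dimethoxy-4-methyl-3-(prop-1-en-2-yl)pent-4-en-2-yl]oxy}(ethenyl)dimethylsilane | C=C[Si](C)(C)O[C@H](C(OC)OC)C(C(C)=C)C(C)=C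
F8 | step 2 | (5S,6S)-6-(dimethoxymethyl)-2,2,4-trimethyl-5-(prop-1-en-2-yl)-5,6-dihydro-2H-1,2-oxasiline | C[Si]1(C)O[C@H](C(OC)OC)[C@@H](C(C)=C)C(C)=C1
F9 | step 9 | (3aS,4S,5S,6S,7S,7aR)-6-ethenyl-5-(3-hydroperoxyprop-1-en-2-yl)-7-hydroxy-6-methyl-3-methylidene-2-oxooctahydro-1-benzofuran-4-yl (2Z)-2-methylbut-2-enoate | C=C[C@]1(C)[C@H](O)[C@@H]2OC(=O)C(=C)[C@H]2[C@@H](OC(=O)/C(C)=C\C)[C@H]1C(=C)COO
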